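**Retrosynthetic overview**

1. Locants: chain C1 (CH2OH) to C15 (alkyne carbon on the ring). The key disconnection is the C7–C8 sp2–sp2 bond: Zr-catalysed methylalumination of the terminal alkyne of dienediyne 11, then Pd/Zn cross-coupling of the alkenylalane with (E,E)-dienyl iodide 19 in the same pot. This one operation also installs the C9 methyl group and the 8E alkene.
2. Enabling feature: the trisubstituted E-alkene C8H=C9(CH3)–C10, whose CH carbon is one end of the bond to be made. It is the retron of syn Me–Al addition to a terminal alkyne C8≡C9; the same motif, C5H=C4(CH3), builds the right half.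
3. Left half (ring + C8–C15): ring–C15 bond by Sonogashira coupling of the regiospecific enol triflate of silylated actinol with (E)-3-methylpent-2-en-4-yn-1-ol; C10=C11 by Horner–Wadsworth–Emmons olefination with a silylpropargyl phosphonate.
4. Right half (C1–C7): carboalumination–iodination of a pentynyl silyl ether, Sonogashira coupling with ethynyltrimethylsilane, hydrozirconation–iodination.
5. Rings: the single cyclohexene ring is not constructed. It comes with its carbinol stereocentre from (4R,6R)-actinol; only its C=C is introduced (step 2). Global desilylation ends the route.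

Key step: step 11

Remark: (4R,6R)-4-hydroxy-2,2,6-trimethylcyclohexanone (actinol), (E)-3-methylpent-2-en-4-yn-1-ol, diethyl [3-(trimethylsilyl)prop-2-yn-1-yl]phosphonate and tert-butyldimethyl(pent-4-yn-1-yloxy)silane are taken as catalogue compounds.

**Route**

Step 1
Reactants: 1 (4R,6R)-4-hydroxy-2,2,6-trimethylcyclohexan-1-one
Product: 2 (4R,6R)-4-[(tert-butyldimethylsilyl)oxy]-2,2,6-trimethylcyclohexan-1-one
Conditions: TBSCl, imidazole, DMF, rt
Reagents that add atoms: tert-butyldimethylsilyl chloride, CC(C)(C)[Si](C)(C)Cl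
Why: Imidazole-promoted silyl ether formation on the unhindered secondary alcohol leaves the carbinol stereocentre untouched and masks the hydroxyl against the organometallic steps that follow.

Step 2
Reactants: 2 (4R,6R)-4-[(tert-butyldimethylsilyl)oxy]-2,2,6-trimethylcyclohexan-1-one
Product: 4 (4R)-4-[(tert-butyldimethylsilyl)oxy]-2,6,6-trimethylcyclohex-1-en-1-yl trifluoromethanesulfonate, via lithium enolate 3 (not isolated)
Conditions: LDA (commercial solution), THF, −78 → 0 °C; then PhNTf2, THF, 0 °C → rt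
Reagents that add atoms: N-phenylbis(trifluoromethanesulfonimide), O=S(=O)(N(c1ccccc1)S(=O)(=O)C(F)(F)F)C(F)(F)F
Why: Enolate O-triflation is regiospecific because the ketone has a single α-hydrogen (C6; C2 is quaternary), the silyloxy group is γ to the carbonyl and cannot β-eliminate, and the C6 stereocentre is erased on purpose while the carbinol centre is not involved.

Step 3
Reactants: 4 (4R)-4-[(tert-butyldimethylsilyl)oxy]-2,6,6-trimethylcyclohex-1-en-1-yl trifluoromethanesulfonate; 5 (2E)-3-methylpent-2-en-4-yn-1-ol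
Product: 6 (2E)-5-{(4R)-4-[(tert-butyldimethylsilyl)oxy]-2,6,6-trimethylcyclohex-1-en-1-yl}-3-methylpent-2-en-4-yn-1-ol
Conditions: Pd(PPh3)4 (cat.), CuI (cat.), Et3N, DMF, degassed, rt → 50 °C
Reagents that add atoms: none
Why: Sonogashira coupling of an alkenyl triflate with a terminal alkyne tolerates the free allylic alcohol and the silyl ether and carries the E geometry of 5 (the future 12E alkene) through unchanged.

Step 4
Reactants: 6 (2E)-5-{(4R)-4-[(tert-butyldimethylsilyl)oxy]-2,6,6-trimethylcyclohex-1-en-1-yl}-3-methylpent-2-en-4-yn-1-ol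
Product: 7 (2E)-5-{(4R)-4-[(tert-butyldimethylsilyl)oxy]-2,6,6-trimethylcyclohex-1-en-1-yl}-3-methylpent-2-en-4-ynal
Conditions: activated MnO2 (excess), CH2Cl2, rt, dark
Reagents that add atoms: none
Why: Allylic oxidation with MnO2 is chemoselective for the primary allylic alcohol, stops at the aldehyde and should leave the enyne, its E geometry and the silyl ether untouched.

Step 5
Reactants: 7 (2E)-5-{(4R)-4-[(tert-butyldimethylsilyl)oxy]-2,6,6-trimethylcyclohex-1-en-1-yl}-3-methylpent-2-en-4-ynal; 8 diethyl [3-(trimethylsilyl)prop-2-yn-1-yl]phosphonate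
Product: 10 tert-butyldimethyl{[(1R)-3,5,5-trimethyl-4-[(3E,5E)-3-methyl-8-(trimethylsilyl)octa-3,5-dien-1,7-diyn-1-yl]cyclohex-3-en-1-yl]oxy}silane, via lithiated phosphonate 9 (not isolated)
Conditions: 8, LiHMDS, THF, −78 °C; then 7, −78 → 0 °C
Reagents that add atoms: none
Why: Horner–Wadsworth–Emmons olefination of an enal with a propargylic phosphonate anion should give the new C10=C11 alkene as the E isomer (reversible addition, elimination through the less hindered anti adduct) and delivers the C8≡C9 alkyne in silyl-capped form.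

Step 6
Reactants: 10 tert-butyldimethyl{[(1R)-3,5,5-trimethyl-4-[(3E,5E)-3-methyl-8-(trimethylsilyl)octa-3,5-dien-1,7-diyn-1-yl]cyclohex-3-en-1-yl]oxy}silane
Product: 11 tert-butyldimethyl{[(1R)-3,5,5-trimethyl-4-[(3E,5E)-3-methylocta-3,5-dien-1,7-diyn-1-yl]cyclohex-3-en-1-yl]oxy}silane
Conditions: K2CO3 (cat.), MeOH/THF, rt
Reagents that add atoms: none
Why: Base-catalysed protodesilylation cleaves only the alkynyl C–SiMe3 bond, whereas the secondary TBS ether is stable to carbonate in methanol.

Step 7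
Reactants: 12 tert-butyldimethyl(pent-4-yn-1-yloxy)silane
Product: 14 (E)-tert-butyl[(5-iodo-4-methylpent-4-en-1-yl)oxy]dimethylsilane, via alkenylalane 13 (not isolated)
Conditions: Me3Al, Cp2ZrCl2 (cat.), CH2Cl2, 0 °C → rt; then I2, THF, −30 → 0 °C
Reagents that add atoms: trimethylaluminium, C[Al](C)C; iodine, II
Why: Zirconium-catalysed carboalumination adds CH3 and Al syn across the terminal alkyne (methyl to the internal carbon), and iodinolysis of the C–Al bond with retention fixes the 4E trisubstituted alkene of the target.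

Step 8
Reactants: 14 (E)-tert-butyl[(5-iodo-4-methylpent-4-en-1-yl)oxy]dimethylsilane; 15 ethynyltrimethylsilane
Product: 16 (E)-tert-butyldimethyl{[4-methyl-7-(trimethylsilyl)hept-4-en-6-yn-1-yl]oxy}silane
Conditions: PdCl2(PPh3)2 (cat.), CuI (cat.), Et3N, THF, rt
Reagents that add atoms: none
Why: Sonogashira coupling of an alkenyl iodide proceeds with retention of the alkene geometry and is fully compatible with the silyl ether.

Step 9
Reactants: 16 (E)-tert-butyldimethyl{[4-methyl-7-(trimethylsilyl)hept-4-en-6-yn-1-yl]oxy}silane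
Product: 17 (E)-tert-butyldimethyl[(4-methylhept-4-en-6-yn-1-yl)oxy]silane
Conditions: K2CO3 (cat.), MeOH, rt
Reagents that add atoms: none
Why: Base-catalysed protodesilylation of the alkynylsilane is selective, since the primary TBS ether withstands carbonate in methanol at room temperature.

Step 10
Reactants: 17 (E)-tert-butyldimethyl[(4-methylhept-4-en-6-yn-1-yl)oxy]silane
Product: 19 tert-butyl{[(4E,6E)-7-iodo-4-methylhepta-4,6-dien-1-yl]oxy}dimethylsilane, via dienylzirconocene chloride 18 (not isolated)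
Conditions: Cp2Zr(H)Cl, THF, rt, dark; then I2, THF, 0 °C
Reagents that add atoms: iodine, II
Why: Hydrozirconation with the Schwartz reagent adds Zr–H syn across the terminal alkyne with Zr on the terminal carbon, and iodinolysis with retention gives the 6E alkenyl iodide without touching the trisubstituted alkene.

Step 11
Reactants: 11 tert-butyldimethyl{[(1R)-3,5,5-trimethyl-4-[(3E,5E)-3-methylocta-3,5-dien-1,7-diyn-1-yl]cyclohex-3-en-1-yl]oxy}silane; 19 tert-butyl{[(4E,6E)-7-iodo-4-methylhepta-4,6-dien-1-yl]oxy}dimethylsilane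
Product: 21 tert-butyl{[(4E,6E,8E,10E,12E)-15-{(4R)-4-[(tert-butyldimethylsilyl)oxy]-2,6,6-trimethylcyclohex-1-en-1-yl}-4,9,13-trimethylpentadeca-4,6,8,10,12-pentaen-14-yn-1-yl]oxy}dimethylsilane, via trienynylalane 20 (not isolated)
Conditions: Me3Al, Cp2ZrCl2 (cat.), ClCH2CH2Cl, 0 °C → rt; evaporation of volatiles; then 19, Pd2(dba)3 (cat.), P(2-furyl)3, ZnCl2 (cat.), THF/DMF, rt, dark
Reagents that add atoms: trimethylaluminium, C[Al](C)C
Why: Cp2ZrCl2 and Me3Al generate an electrophilic methyl–Zr/Al species that adds CH3 and metal syn across the terminal C≡C of 11, methyl to the internal carbon (future C9) and metal to the terminal CH (future C8), and Zr-to-Al exchange gives alkenylalane 20; after evaporation of excess Me3Al, oxidative addition of Pd(0) into the C–I bond of 19, Al→Zn→Pd transmetalation and reductive elimination form the C7–C8 bond. The closest known reaction type is the tandem Zr-catalysed carboalumination/Pd-catalysed Negishi alkenyl–alkenyl coupling of conjugated enynes with alkenyl iodides. No ring is closed and no stereocentre is formed; the new stereo-element, the 8E trisubstituted alkene, is controlled by the syn stereospecificity of carbometalation and by retention at both sp2 carbons in the coupling, which also carries the 4E,6E geometry of 19 and the 10E,12E geometry of 11 through unchanged. The step needs chemoselectivity for the terminal over the internal alkyne, regioselectivity for Al at the CH terminus, and alkenyl over methyl transfer: the C14≡C15 alkyne is disubstituted and shielded by the tetrasubstituted ring alkene with its gem-dimethyl group and by the C13 methyl group, so it should carbometalate far more slowly; metal at the terminal carbon is the intrinsic preference of terminal alkynes; and sp2 groups transfer from Al/Zn to Pd faster than methyl once free Me3Al is removed. The two silyl ethers are inert to Me3Al at room temperature and mask the hydroxyl groups that would otherwise protonate the alane.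

Step 12
Reactants: 21 tert-butyl{[(4E,6E,8E,10E,12E)-15-{(4R)-4-[(tert-butyldimethylsilyl)oxy]-2,6,6-trimethylcyclohex-1-en-1-yl}-4,9,13-trimethylpentadeca-4,6,8,10,12-pentaen-14-yn-1-yl]oxy}dimethylsilane
Product: 22 (4E,6E,8E,10E,12E)-15-[(4R)-4-hydroxy-2,6,6-trimethylcyclohex-1-en-1-yl]-4,9,13-trimethylpentadeca-4,6,8,10,12-pentaen-14-yn-1-ol
Conditions: TBAF, THF, 0 °C → rt, dark; aqueous work-up
Reagents that add atoms: none
Why: Fluoride-mediated desilylation should cleave the primary and the secondary TBS ether under near-neutral conditions that the pentaenyne tolerates, and it affects neither the stereocentre nor any alkene geometry.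

**Compound list**

1 | (4R,6R)-4-hydroxy-2,2,6-trimethylcyclohexan-1-one | CC1(C)C[C@H](O)C[C@@H](C)C1=O | starting material
2 | (4R,6R)-4-[(tert-butyldimethylsilyl)oxy]-2,2,6-trimethylcyclohexan-1-one | CC1(C)C[C@H](O[Si](C)(C)C(C)(C)C)C[C@@H](C)C1=O | intermediate
3 | lithium (4R)-4-[(tert-butyldimethylsilyl)oxy]-2,6,6-trimethylcyclohex-1-en-1-olate | CC1=C(O[Li])C(C)(C)C[C@H](O[Si](C)(C)C(C)(C)C)C1 | intermediate (not isolated)
4 | (4R)-4-[(tert-butyldimethylsilyl)oxy]-2,6,6-trimethylcyclohex-1-en-1-yl trifluoromethanesulfonate | CC1=C(OS(=O)(=O)C(F)(F)F)C(C)(C)C[C@H](O[Si](C)(C)C(C)(C)C)C1 | intermediate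
5 | (2E)-3-methylpent-2-en-4-yn-1-ol | C#C/C(C)=C/CO | starting material
6 | (2E)-5-{(4R)-4-[(tert-butyldimethylsilyl)oxy]-2,6,6-trimethylcyclohex-1-en-1-yl}-3-methylpent-2-en-4-yn-1-ol | CC1=C(C#C/C(C)=C/CO)C(C)(C)C[C@H](O[Si](C)(C)C(C)(C)C)C1 | intermediate
7 | (2E)-5-{(4R)-4-[(tert-butyldimethylsilyl)oxy]-2,6,6-trimethylcyclohex-1-en-1-yl}-3-methylpent-2-en-4-ynal | CC1=C(C#C/C(C)=C/C=O)C(C)(C)C[C@H](O[Si](C)(C)C(C)(C)C)C1 | intermediate
8 | diethyl [3-(trimethylsilyl)prop-2-yn-1-yl]phosphonate | CCOP(=O)(CC#C[Si](C)(C)C)OCC | starting material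
9 | diethyl [1-lithio-3-(trimethylsilyl)prop-2-yn-1-yl]phosphonate | CCOP(=O)(OCC)C([Li])C#C[Si](C)(C)C | intermediate (not isolated)
10 | tert-butyldimethyl{[(1R)-3,5,5-trimethyl-4-[(3E,5E)-3-methyl-8-(trimethylsilyl)octa-3,5-dien-1,7-diyn-1-yl]cyclohex-3-en-1-yl]oxy}silane | CC1=C(C#C/C(C)=C/C=C/C#C[Si](C)(C)C)C(C)(C)C[C@H](O[Si](C)(C)C(C)(C)C)C1 | intermediate
11 | tert-butyldimethyl{[(1R)-3,5,5-trimethyl-4-[(3E,5E)-3-methylocta-3,5-dien-1,7-diyn-1-yl]cyclohex-3-en-1-yl]oxy}silane | CC1=C(C#C/C(C)=C/C=C/C#C)C(C)(C)C[C@H](O[Si](C)(C)C(C)(C)C)C1 | intermediate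
12 | tert-butyldimethyl(pent-4-yn-1-yloxy)silane | C#CCCCO[Si](C)(C)C(C)(C)C | starting material
13 | (E)-{5-[(tert-butyldimethylsilyl)oxy]-2-methylpent-1-en-1-yl}dimethylalane | C[Al](C)/C=C(\C)CCCO[Si](C)(C)C(C)(C)C | intermediate (not isolated)
14 | (E)-tert-butyl[(5-iodo-4-methylpent-4-en-1-yl)oxy]dimethylsilane | I/C=C(\C)CCCO[Si](C)(C)C(C)(C)C | intermediate
15 | ethynyltrimethylsilane | C#C[Si](C)(C)C | starting material
16 | (E)-tert-butyldimethyl{[4-methyl-7-(trimethylsilyl)hept-4-en-6-yn-1-yl]oxy}silane | C[Si](C)(C)C#C/C=C(\C)CCCO[Si](C)(C)C(C)(C)C | intermediate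
17 | (E)-tert-butyldimethyl[(4-methylhept-4-en-6-yn-1-yl)oxy]silane | C#C/C=C(\C)CCCO[Si](C)(C)C(C)(C)C | intermediate
18 | chlorobis(cyclopentadienyl){(1E,3E)-7-[(tert-butyldimethylsilyl)oxy]-4-methylhepta-1,3-dien-1-yl}zirconium | Cl[Zr](/C=C/C=C(\C)CCCO[Si](C)(C)C(C)(C)C)(C1C=CC=C1)C1C=CC=C1 | intermediate (not isolated)
19 | tert-butyl{[(4E,6E)-7-iodo-4-methylhepta-4,6-dien-1-yl]oxy}dimethylsilane | I/C=C/C=C(\C)CCCO[Si](C)(C)C(C)(C)C | intermediate
20 | {(1E,3E,5E)-8-{(4R)-4-[(tert-butyldimethylsilyl)oxy]-2,6,6-trimethylcyclohex-1-en-1-yl}-2,6-dimethylocta-1,3,5-trien-7-yn-1-yl}dimethylalane | CC1=C(C#C/C(C)=C/C=C/C(C)=C/[Al](C)C)C(C)(C)C[C@H](O[Si](C)(C)C(C)(C)C)C1 | intermediate (not isolated)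
21 | tert-butyl{[(4E,6E,8E,10E,12E)-15-{(4R)-4-[(tert-butyldimethylsilyl)oxy]-2,6,6-trimethylcyclohex-1-en-1-yl}-4,9,13-trimethylpentadeca-4,6,8,10,12-pentaen-14-yn-1-yl]oxy}dimethylsilane | CC1=C(C#C/C(C)=C/C=C/C(C)=C/C=C/C=C(\C)CCCO[Si](C)(C)C(C)(C)C)C(C)(C)C[C@H](O[Si](C)(C)C(C)(C)C)C1 | intermediate
22 | (4E,6E,8E,10E,12E)-15-[(4R)-4-hydroxy-2,6,6-trimethylcyclohex-1-en-1-yl]-4,9,13-trimethylpentadeca-4,6,8,10,12-pentaen-14-yn-1-ol | CC1=C(C#C/C(C)=C/C=C/C(C)=C/C=C/C=C(\C)CCCO)C(C)(C)C[C@H](O)C1 | target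

**Step count and risks**

Total steps: 12. Longest linear sequence: 8 steps (steps 1–6, 11, 12).

Steps most likely to fail:

1. Step 11. The alane 20 may be lost between the two stages (protodealumination during evaporation, methyl instead of alkenyl transfer to palladium), or iodide 19 may isomerise under the Lewis-acidic Al/Zr residues. The fallback separates the two events and reverses the polarity; it sets out from 11 and 17 and comes back at 21. Alane 20, generated from 11 as in step 11, would be quenched with iodine (THF, −30 → 0 °C) to give tert-butyl{[(1R)-4-[(3E,5E,7E)-8-iodo-3,7-dimethylocta-3,5,7-trien-1-yn-1-yl]-3,5,5-trimethylcyclohex-3-en-1-yl]oxy}dimethylsilane F1. Enyne 17 would be hydroborated with pinacolborane (cat. Cp2Zr(H)Cl, CH2Cl2, rt) to give tert-butyldimethyl{[(4E,6E)-4-methyl-7-(4,4,5,5-tetramethyl-1,3,2-dioxaborolan-2-yl)hepta-4,6-dien-1-yl]oxy}silane F2. Suzuki–Miyaura coupling of the two (Pd(PPh3)4, aq. KOH, THF, rt, dark) should give 21.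

2. Step 5. The ambident propargyl/allenyl anion 9 may give allenic by-products, or E/Z control in the olefination may be insufficient, leaving isomers that are hard to separate at the polyene stage. The fallback builds the same C10=C11 alkene by a one-carbon iodo-olefination and attaches the alkyne afterwards; it sets out from 7 and comes back at 10. Takai olefination of 7 (CrCl2, CHI3, THF, 0 °C) should give tert-butyl{[(1R)-4-[(3E,5E)-6-iodo-3-methylhexa-3,5-dien-1-yn-1-yl]-3,5,5-trimethylcyclohex-3-en-1-yl]oxy}dimethylsilane F3. Sonogashira coupling of this iodide with ethynyltrimethylsilane 15 (PdCl2(PPh3)2, CuI, Et3N, THF, rt) should give 10.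

3. Step 3. Oxidative addition into the hindered, tetrasubstituted enol triflate 4 may be slower than copper-mediated homocoupling of 5 or hydrolysis of the triflate. The fallback makes the ring–alkyne bond by carbonyl addition and the ring alkene by dehydration; it sets out from 2 and 5 and comes back at 6. Enynol 5 would be doubly deprotonated (n-BuLi, 2 equiv, THF, −78 → 0 °C) to lithium (2E)-5-lithio-3-methylpent-2-en-4-yn-1-olate F4. Its addition to ketone 2 should give (4R,6R)-4-[(tert-butyldimethylsilyl)oxy]-1-[(3E)-5-hydroxy-3-methylpent-3-en-1-yn-1-yl]-2,2,6-trimethylcyclohexan-1-ol F5, as C1 epimers that converge later. Selective acetylation of the primary alcohol (Ac2O, pyridine, 0 °C) should give (2E)-5-{(4R,6R)-4-[(tert-butyldimethylsilyl)oxy]-1-hydroxy-2,2,6-trimethylcyclohexyl}-3-methylpent-2-en-4-yn-1-yl acetate F6. Dehydration of the tertiary propargylic alcohol (POCl3, pyridine, 60–90 °C) can only give the endocyclic alkene because the other neighbour is quaternary, and should give (2E)-5-{(4R)-4-[(tert-butyldimethylsilyl)oxy]-2,6,6-trimethylcyclohex-1-en-1-yl}-3-methylpent-2-en-4-yn-1-yl acetate F7. Methanolysis (K2CO3, MeOH, rt) returns 6.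

**Further compounds**

F1 | step 11 | tert-butyl{[(1R)-4-[(3E,5E,7E)-8-iodo-3,7-dimethylocta-3,5,7-trien-1-yn-1-yl]-3,5,5-trimethylcyclohex-3-en-1-yl]oxy}dimethylsilane | CC1=C(C#C/C(C)=C/C=C/C(C)=C/I)C(C)(C)C[C@H](O[Si](C)(C)C(C)(C)C)C1
F2 | step 11 | tert-butyldimethyl{[(4E,6E)-4-methyl-7-(4,4,5,5-tetramethyl-1,3,2-dioxaborolan-2-yl)hepta-4,6-dien-1-yl]oxy}silane | CC1(C)OB(/C=C/C=C(\C)CCCO[Si](C)(C)C(C)(C)C)OC1(C)C
F3 | step 5 | tert-butyl{[(1R)-4-[(3E,5E)-6-iodo-3-methylhexa-3,5-dien-1-yn-1-yl]-3,5,5-trimethylcyclohex-3-en-1-yl]oxy}dimethylsilane | CC1=C(C#C/C(C)=C/C=C/I)C(C)(C)C[C@H](O[Si](C)(C)C(C)(C)C)C1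
F4 | step 3 | lithium (2E)-5-lithio-3-methylpent-2-en-4-yn-1-olate | [Li]C#C/C(C)=C/CO[Li]
F5 | step 3 | (4R,6R)-4-[(tert-butyldimethylsilyl)oxy]-1-[(3E)-5-hydroxy-3-methylpent-3-en-1-yn-1-yl]-2,2,6-trimethylcyclohexan-1-ol (C1 epimers) | CC1(C)C[C@H](O[Si](C)(C)C(C)(C)C)C[C@@H](C)C1(O)C#C/C(C)=C/CO
F6 | step 3 | (2E)-5-{(4R,6R)-4-[(tert-butyldimethylsilyl)oxy]-1-hydroxy-2,2,6-trimethylcyclohexyl}-3-methylpent-2-en-4-yn-1-yl acetate (C1 epimers) | CC1(C)C[C@H](O[Si](C)(C)C(C)(C)C)C[C@@H](C)C1(O)C#C/C(C)=C/COC(C)=O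
F7 | step 3 | (2E)-5-{(4R)-4-[(tert-butyldimethylsilyl)oxy]-2,6,6-trimethylcyclohex-1-en-1-yl}-3-methylpent-2-en-4-yn-1-yl acetate | CC1=C(C#C/C(C)=C/COC(C)=O)C(C)(C)C[C@H](O[Si](C)(C)C(C)(C)C)C1
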